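I have 40 min in each flask, so time is my first question: does the substrate get through it?

the same everywhere: partner 1.44 M; time 40 min
- violet: substrate 0.30 M
- blue: substrate 0.60 M
- grey: substrate 1.2 M
- red: substrate 2.5 M

    substrate + partner ⇌ intermediate A (K1 = 2.5 M⁻¹, k1 = 0.091 M⁻¹ s⁻¹)
    substrate + partner → intermediate B (k2 = 0.0063 M⁻¹ s⁻¹)
    intermediate A → intermediate C (k3 = 0.0017 s⁻¹)
    partner + intermediate B ⇌ target (K4 = 5.8 M⁻¹, k4 = 0.052 M⁻¹ s⁻¹)
    intermediate B ⇌ intermediate C (K5 = 0.32, k5 = 0.012 s⁻¹)
    substrate ⇌ dormant form (K6 = 0.55, k6 = 0.0053 s⁻¹)
    target → over-reaction product (k7 = 9.6 × 10⁻⁶ s⁻¹)

1. [target] at the end for violet, blue, grey, red, in this order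
2. how the row runs (falls, then rises / rises all the way / hardly changes / rises, then falls / falls all the way)

- "hardly changes" means that all values lie within two and a half points (for a concentration: within two and a half percent of the largest)
- run time (violet): 40 min

In violet, intermediate A goes on to intermediate C with a half-life of 6.8 min, so 5.88 half-lives fit into the run. Target decays with a half-life of 20 h, far longer than the run, so I count no loss there. Counting gives me ceilings for target, not its value: step 4 runs both ways.

So what does a target cost? Intermediate B holds one partner, and the step to target adds another, so each target costs two partners.

Now I solve both ends. At a low charge, target cannot pass the substrate charged. At a high charge, each substrate that enters the intermediates takes one partner. If the whole charge has entered, target cannot pass the spare partner, the partner charge minus the substrate charge. The two limits meet at a substrate charge of 0.720 M, half the partner charge, which I call the crossing charge. Below it, substrate is the limiting reagent for target; above it, the spare partner caps target once the whole charge has entered.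

Where do the flasks lie? Violet and blue stand below the crossing charge, so their ceilings are 0.30 M and 0.60 M. Grey stands above it, with a spare partner of 0.240 M. Red holds more substrate than partner, so its partner can serve at most 57.6% of its substrate, one each. I commit to a row that rises, then falls, turning near 0.720 M.

The forecast gives 0.24 M, 0.43 M, 0.59 M and 0.64 M, and says rises all the way: “the row flattens, but by my rough estimate it is still rising”. Here we differ, since my ceiling falls past the crossing charge.

The flasks give 0.235 M, 0.388 M, 0.276 M and 0.0504 M, so the row rises, then falls. The turn reads 0.73 M, close to the crossing charge of 0.720 M. Grey stands at 0.276 M, above its spare partner of 0.240 M, with 6.5% of its substrate still free at 40.0 min. Red is charged at 3.47 times the crossing charge, and at 400 min it holds partner at 0% of its charge and target at 0% of the substrate charged.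

The numbers were drawn at random within sensible limits; the run is a simulation.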